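**Plan**

- Retrosynthesis: after the three silyl groups are removed, ring A is cut at C4a–C5 and C8–C8a (flavanone numbering). This gives a 5-(phenylsulfinyl)-2,3-dihydropyran-4-one carrying ring B, and a 1-methoxy-3-silyloxy diene that supplies C5–C8, the C7 oxygen and the C8 side chain. The diene is cut once more at the C8–CH2 bond of the side chain.
- Enabling feature: ring A is a benzene joined to the pyranone ring C only through C4a–C8a, with C4a α and the oxygen-bearing C8a β to the C4 ketone. It has hydrogen at C5 and C6, oxygen at C7 and a carbon chain at C8. C4a=C8a therefore maps onto an enone alkene and C5–C8 onto a Danishefsky-type diene, and loss of PhSOH and MeOH supplies the aromatic oxidation level.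
- Forward order: ring C is made first by a hetero-Diels–Alder reaction of the ring-B aldehyde, then sulfur is placed on C5. The side chain is joined to the diene by enolate alkylation. Ring A is closed last by cycloaddition and aromatisation, followed by global desilylation.
- Stereochemistry: C2 (S) comes from the (S)-BINOL/Ti(O-iPr)4-catalysed hetero-Diels–Alder step. The (E)-olefin comes from SeO2 oxidation of prenyl acetate. Neither is touched afterwards.

Key step: step 11

Assumption: the (S)-BINOL–titanium catalyst is taken to direct the diene to the Si face of the silylated aryl aldehyde, as in related additions to benzaldehyde, which gives the (2S) centre; if the sense proves opposite, (R)-BINOL is used instead.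

**Route**

Step 1
Reactants: 1 prenyl acetate (3-methylbut-2-enyl acetate)
Product: 2 (E)-4-hydroxy-3-methylbut-2-enyl acetate
Conditions: SeO2 (cat.), t-BuOOH, CH2Cl2, rt
Reagents that add atoms: tert-butyl hydroperoxide, CC(C)(C)OO (terminal oxygen source); SeO2, O=[Se]=O (catalytic oxygen carrier)
Why: Catalytic SeO2/t-BuOOH allylic oxidation (ene reaction followed by [2,3]-shift) is known to hydroxylate the methyl group trans to the chain of a prenyl unit, which fixes the (E)-olefin; any over-oxidised enal is removed by chromatography.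

Step 2
Reactants: 2 (E)-4-hydroxy-3-methylbut-2-enyl acetate
Product: 3 (E)-4-(tert-butyldimethylsilyloxy)-3-methylbut-2-enyl acetate
Conditions: TBSCl, imidazole, CH2Cl2, 0 °C → rt
Reagents that add atoms: tert-butyldimethylsilyl chloride, CC(C)(C)[Si](C)(C)Cl
Why: Imidazole-promoted silylation of a primary allylic alcohol is routine and leaves the acetate untouched.

Step 3
Reactants: 3 (E)-4-(tert-butyldimethylsilyloxy)-3-methylbut-2-enyl acetate
Product: 4 (E)-4-(tert-butyldimethylsilyloxy)-3-methylbut-2-en-1-ol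
Conditions: K2CO3 (cat.), MeOH, 0 °C
Reagents that add atoms: none
Why: Base-catalysed methanolysis (transesterification) removes the acetate, and the alkyl silyl ether is stable to K2CO3/MeOH at this temperature.

Step 4
Reactants: 4 (E)-4-(tert-butyldimethylsilyloxy)-3-methylbut-2-en-1-ol
Product: 5 (E)-(4-bromo-2-methylbut-2-enyloxy)(tert-butyl)dimethylsilane
Conditions: CBr4, PPh3, CH2Cl2, 0 °C
Reagents that add atoms: carbon tetrabromide, BrC(Br)(Br)Br
Why: The Appel reaction converts the primary allylic alcohol into the bromide by SN2 displacement at the unhindered CH2, without allylic transposition or loss of olefin geometry.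

Step 5
Reactants: 6 (E)-4-methoxybut-3-en-2-one; 5 (E)-(4-bromo-2-methylbut-2-enyloxy)(tert-butyl)dimethylsilane
Product: 7 (1E,6E)-8-(tert-butyldimethylsilyloxy)-1-methoxy-7-methylocta-1,6-dien-3-one
Conditions: LiHMDS, THF, −78 °C; then 5, DMPU, −78 → −30 °C
Reagents that add atoms: none
Why: Kinetic deprotonation of the methyl group of the vinylogous ester gives the cross-conjugated lithium enolate, and its C-alkylation by a primary allylic bromide is the acyclic counterpart of the Stork–Danheiser alkylation.

Step 6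
Reactants: 7 (1E,6E)-8-(tert-butyldimethylsilyloxy)-1-methoxy-7-methylocta-1,6-dien-3-one
Product: 8 (1E,3Z,6E)-8-(tert-butyldimethylsilyloxy)-1-methoxy-7-methyl-3-(trimethylsilyloxy)octa-1,3,6-triene
Conditions: TMSOTf, Et3N, Et2O, 0 °C
Reagents that add atoms: trimethylsilyl trifluoromethanesulfonate, C[Si](C)(C)OS(=O)(=O)C(F)(F)F
Why: Soft enolisation with TMSOTf/Et3N, the standard way to Danishefsky-type dienes, can only occur toward C4 and under these equilibrating conditions should favour the (3Z)-enol silane, which places the chain on the outside of the s-cis diene.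

Step 7
Reactants: 9 3,4-dihydroxybenzaldehyde
Product: 10 3,4-bis(tert-butyldimethylsilyloxy)benzaldehyde
Conditions: TBSCl, imidazole, DMF, rt
Reagents that add atoms: tert-butyldimethylsilyl chloride, CC(C)(C)[Si](C)(C)Cl
Why: Double silylation of the catechol masks both acidic phenols for the titanium-catalysed step and makes the aldehyde soluble and non-chelating.

Step 8
Reactants: 10 3,4-bis(tert-butyldimethylsilyloxy)benzaldehyde; 11 (E)-1-methoxy-3-(trimethylsilyloxy)buta-1,3-diene (Danishefsky's diene)
Product: 13 (2S)-2-[3,4-bis(tert-butyldimethylsilyloxy)phenyl]-2,3-dihydro-4H-pyran-4-one, via Mukaiyama aldol silyl ether 12 (not isolated)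
Conditions: (S)-BINOL (20 mol %), Ti(O-iPr)4 (10 mol %), CF3CO2H (cat.), 4 Å MS, Et2O, −20 °C; then CF3CO2H, CH2Cl2, 0 °C
Reagents that add atoms: none
Why: This is a Keck-type formal hetero-Diels–Alder reaction, a Ti–BINOL-catalysed Mukaiyama aldol addition followed by acid-induced ring closure with loss of methanol, in which the chiral titanium complex shields one aldehyde face so that C–C bond formation on the Si face sets the (2S) centre.

Step 9
Reactants: 13 (2S)-2-[3,4-bis(tert-butyldimethylsilyloxy)phenyl]-2,3-dihydro-4H-pyran-4-one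
Product: 15 (2S)-2-[3,4-bis(tert-butyldimethylsilyloxy)phenyl]-5-(phenylthio)-2,3-dihydro-4H-pyran-4-one, via chloro sulfide adduct 14 (not isolated)
Conditions: PhSCl, CH2Cl2, −78 °C; then Et3N, −78 → 0 °C
Reagents that add atoms: benzenesulfenyl chloride, ClSc1ccccc1
Why: Electrophilic sulfenylation at the nucleophilic enol-ether carbon C5, as in the sulfenylation of glycals and enaminones, gives an α-chloro ether that loses HCl on adding amine because C5–H is α to the ketone.

Step 10
Reactants: 15 (2S)-2-[3,4-bis(tert-butyldimethylsilyloxy)phenyl]-5-(phenylthio)-2,3-dihydro-4H-pyran-4-one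
Product: 16 (2S)-2-[3,4-bis(tert-butyldimethylsilyloxy)phenyl]-5-(phenylsulfinyl)-2,3-dihydro-4H-pyran-4-one (both configurations at sulfur)
Conditions: mCPBA (1.0 equiv), CH2Cl2, −78 °C
Reagents that add atoms: 3-chloroperbenzoic acid, O=C(OO)c1cccc(Cl)c1
Why: One equivalent of peracid at low temperature oxidises the sulfide chemoselectively to the sulfoxide, the push–pull alkene and the silyl ethers being inert; the mixture of sulfur epimers is used as such because sulfur is lost in the next step.

Step 11
Reactants: 16 (2S)-2-[3,4-bis(tert-butyldimethylsilyloxy)phenyl]-5-(phenylsulfinyl)-2,3-dihydro-4H-pyran-4-one; 8 (1E,3Z,6E)-8-(tert-butyldimethylsilyloxy)-1-methoxy-7-methyl-3-(trimethylsilyloxy)octa-1,3,6-triene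
Product: 20 (2S)-2-[3,4-bis(tert-butyldimethylsilyloxy)phenyl]-8-[(E)-4-(tert-butyldimethylsilyloxy)-3-methylbut-2-enyl]-7-hydroxychroman-4-one, via cycloadduct 17 (not isolated), via enone sulfoxide 18 (not isolated), via dienone tautomer 19 (not isolated)
Conditions: 8 (1.5 equiv), ZnBr2 (0.2 equiv), CH2Cl2, −20 °C → rt; then 0.005 M HCl, THF–H2O, 0 °C; then toluene, 60 °C
Reagents that add atoms: none
Why: Proposed new method: diene 8, electron-rich at its chain-bearing terminus, should add across the C5=C6 alkene of 16 (made electron-poor by the C4 ketone and the zinc-chelated sulfinyl group) so that this terminus bonds to the oxygen-bearing β-carbon (future C8a) and the methoxy-bearing terminus to the sulfinyl carbon (future C4a), a normal-demand [4+2] cycloaddition, or its stepwise Mukaiyama–Michael/ring-closure equivalent, that closes ring A as a six-membered carbocycle through two C–C bonds and gives 17. Cold dilute acid then hydrolyses the enol silane and expels methanol from C5 to give enone 18, in which the only β-hydrogen available to sulfur is the one on C8a, held cis to the sulfinyl group by the suprafacial addition; warming should therefore bring about syn-elimination (Ei) of benzenesulfenic acid across C4a–C8a, and dienone 19 tautomerises to phenol 20. The closest known reactions are Diels–Alder/aromatisation sequences of sulfinylquinones and of 3-activated chromones with 1-alkoxy-3-silyloxy dienes, in which a sulfenic acid and an alcohol are likewise lost to reveal a phenol; a 5-sulfinyl dihydropyranone has not been used in this way. No stereocentre is created in 20, since the transient centres at C4a, C5, C8, C8a and sulfur are all erased, so facial and endo/exo selectivity are immaterial, and C2 is not enolisable and sees no base that could open ring C, so it stays (S). The selectivities that matter are regiochemistry (chain at C8, oxygen at C7), secured by the polarity match between the nucleophilic diene terminus and the enone β-carbon, and the order of the two eliminations, secured by running the acid step cold before any heating so that sulfur cannot eliminate toward C5.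

Step 12
Reactants: 20 (2S)-2-[3,4-bis(tert-butyldimethylsilyloxy)phenyl]-8-[(E)-4-(tert-butyldimethylsilyloxy)-3-methylbut-2-enyl]-7-hydroxychroman-4-one
Product: 21 (2S)-2-(3,4-dihydroxyphenyl)-7-hydroxy-8-[(E)-4-hydroxy-3-methylbut-2-enyl]chroman-4-one
Conditions: HF·pyridine, pyridine, THF, 0 °C → rt (argon)
Reagents that add atoms: none
Why: Fluoride cleaves the two aryl and the one primary silyl ether under buffered acidic conditions, which avoids the base-induced retro-oxa-Michael opening to the chalcone that would racemise C2.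

**Compound list**

1 | prenyl acetate | CC(C)=CCOC(C)=O | starting material
2 | (E)-4-hydroxy-3-methylbut-2-enyl acetate | CC(=O)OC/C=C(\C)CO | intermediate
3 | (E)-4-(tert-butyldimethylsilyloxy)-3-methylbut-2-enyl acetate | CC(=O)OC/C=C(\C)CO[Si](C)(C)C(C)(C)C | intermediate
4 | (E)-4-(tert-butyldimethylsilyloxy)-3-methylbut-2-en-1-ol | OC/C=C(\C)CO[Si](C)(C)C(C)(C)C | intermediate
5 | (E)-(4-bromo-2-methylbut-2-enyloxy)(tert-butyl)dimethylsilane | BrC/C=C(\C)CO[Si](C)(C)C(C)(C)C | intermediate
6 | (E)-4-methoxybut-3-en-2-one | CO/C=C/C(C)=O | starting material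
7 | (1E,6E)-8-(tert-butyldimethylsilyloxy)-1-methoxy-7-methylocta-1,6-dien-3-one | CO/C=C/C(=O)CC/C=C(\C)CO[Si](C)(C)C(C)(C)C | intermediate
8 | (1E,3Z,6E)-8-(tert-butyldimethylsilyloxy)-1-methoxy-7-methyl-3-(trimethylsilyloxy)octa-1,3,6-triene | CO/C=C/C(=C/C/C=C(\C)CO[Si](C)(C)C(C)(C)C)O[Si](C)(C)C | intermediate
9 | 3,4-dihydroxybenzaldehyde | O=Cc1ccc(O)c(O)c1 | starting material
10 | 3,4-bis(tert-butyldimethylsilyloxy)benzaldehyde | O=Cc1ccc(O[Si](C)(C)C(C)(C)C)c(O[Si](C)(C)C(C)(C)C)c1 | intermediate
11 | (E)-1-methoxy-3-(trimethylsilyloxy)buta-1,3-diene | CO/C=C/C(=C)O[Si](C)(C)C | starting material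
12 | (1E,5S)-5-[3,4-bis(tert-butyldimethylsilyloxy)phenyl]-1-methoxy-5-(trimethylsilyloxy)pent-1-en-3-one | CO/C=C/C(=O)C[C@H](O[Si](C)(C)C)c1ccc(O[Si](C)(C)C(C)(C)C)c(O[Si](C)(C)C(C)(C)C)c1 | intermediate
13 | (2S)-2-[3,4-bis(tert-butyldimethylsilyloxy)phenyl]-2,3-dihydro-4H-pyran-4-one | O=C1C=CO[C@H](c2ccc(O[Si](C)(C)C(C)(C)C)c(O[Si](C)(C)C(C)(C)C)c2)C1 | intermediate
14 | (2S)-2-[3,4-bis(tert-butyldimethylsilyloxy)phenyl]-6-chloro-5-(phenylthio)oxan-4-one (mixture at C5 and C6) | O=C1C(Sc2ccccc2)C(Cl)O[C@H](c2ccc(O[Si](C)(C)C(C)(C)C)c(O[Si](C)(C)C(C)(C)C)c2)C1 | intermediate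
15 | (2S)-2-[3,4-bis(tert-butyldimethylsilyloxy)phenyl]-5-(phenylthio)-2,3-dihydro-4H-pyran-4-one | O=C1C(Sc2ccccc2)=CO[C@H](c2ccc(O[Si](C)(C)C(C)(C)C)c(O[Si](C)(C)C(C)(C)C)c2)C1 | intermediate
16 | (2S)-2-[3,4-bis(tert-butyldimethylsilyloxy)phenyl]-5-(phenylsulfinyl)-2,3-dihydro-4H-pyran-4-one (both sulfur epimers) | O=C1C(S(=O)c2ccccc2)=CO[C@H](c2ccc(O[Si](C)(C)C(C)(C)C)c(O[Si](C)(C)C(C)(C)C)c2)C1 | intermediate
17 | (2S)-2-[3,4-bis(tert-butyldimethylsilyloxy)phenyl]-8-[(E)-4-(tert-butyldimethylsilyloxy)-3-methylbut-2-enyl]-5-methoxy-4a-(phenylsulfinyl)-7-(trimethylsilyloxy)-4a,5,8,8a-tetrahydrochroman-4-one (mixture at C4a, C5, C8, C8a and sulfur) | COC1C=C(O[Si](C)(C)C)C(C/C=C(\C)CO[Si](C)(C)C(C)(C)C)C2O[C@H](c3ccc(O[Si](C)(C)C(C)(C)C)c(O[Si](C)(C)C(C)(C)C)c3)CC(=O)C12S(=O)c1ccccc1 | intermediate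
18 | (2S)-2-[3,4-bis(tert-butyldimethylsilyloxy)phenyl]-8-[(E)-4-(tert-butyldimethylsilyloxy)-3-methylbut-2-enyl]-4a-(phenylsulfinyl)-8,8a-dihydro-2H-chromene-4,7(3H,4aH)-dione (mixture at C4a, C8, C8a and sulfur) | C/C(=C\CC1C(=O)C=CC2(S(=O)c3ccccc3)C1O[C@H](c1ccc(O[Si](C)(C)C(C)(C)C)c(O[Si](C)(C)C(C)(C)C)c1)CC2=O)CO[Si](C)(C)C(C)(C)C | intermediate
19 | (2S)-2-[3,4-bis(tert-butyldimethylsilyloxy)phenyl]-8-[(E)-4-(tert-butyldimethylsilyloxy)-3-methylbut-2-enyl]-2,3-dihydrochromene-4,7(8H)-dione (keto tautomer of 20) | C/C(=C\CC1C(=O)C=CC2=C1O[C@H](c1ccc(O[Si](C)(C)C(C)(C)C)c(O[Si](C)(C)C(C)(C)C)c1)CC2=O)CO[Si](C)(C)C(C)(C)C | intermediate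
20 | (2S)-2-[3,4-bis(tert-butyldimethylsilyloxy)phenyl]-8-[(E)-4-(tert-butyldimethylsilyloxy)-3-methylbut-2-enyl]-7-hydroxychroman-4-one | C/C(=C\Cc1c(O)ccc2c1O[C@H](c1ccc(O[Si](C)(C)C(C)(C)C)c(O[Si](C)(C)C(C)(C)C)c1)CC2=O)CO[Si](C)(C)C(C)(C)C | intermediate
21 | (2S)-2-(3,4-dihydroxyphenyl)-7-hydroxy-8-[(E)-4-hydroxy-3-methylbut-2-enyl]chroman-4-one | C/C(=C\Cc1c(O)ccc2c1O[C@H](c1ccc(O)c(O)c1)CC2=O)CO | target

**Count and risks**

Total step count: 12. Longest linear sequence: 8 steps (steps 1–6, 11 and 12, from prenyl acetate).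

Steps most likely to fail:

1. Step 11 (proposed new method). The dienophile may be too sluggish at temperatures where the sulfoxide is still intact. Benzenesulfenic acid may be lost toward C5 before methanol is expelled, which blocks aromatisation. The allylic sulfoxide in the enone stage may undergo a [2,3]-shift, or ring C may open by retro-oxa-Michael reaction. Fallback with known chemistry: ring A is bought instead of built. It sets out from bromide 5, which C-alkylates 2,4-dihydroxyacetophenone (CC(=O)c1ccc(O)cc1O) between its two hydroxyls (aqueous KOH, 0 °C) to give 1-{2,4-dihydroxy-3-[(E)-4-(tert-butyldimethylsilyloxy)-3-methylbut-2-enyl]phenyl}ethanone F1. Pyrrolidine-mediated aldol condensation of this ketone with aldehyde 10 (EtOH, 60 °C) passes through (E)-3-[3,4-bis(tert-butyldimethylsilyloxy)phenyl]-1-{2,4-dihydroxy-3-[(E)-4-(tert-butyldimethylsilyloxy)-3-methylbut-2-enyl]phenyl}prop-2-en-1-one F2. This chalcone closes by oxa-Michael addition to racemic 2-[3,4-bis(tert-butyldimethylsilyloxy)phenyl]-8-[(E)-4-(tert-butyldimethylsilyloxy)-3-methylbut-2-enyl]-7-hydroxychroman-4-one F3. Preparative HPLC on a polysaccharide chiral phase separates the enantiomers; the (2R)-enantiomer of the silylated flavanone F4 is set aside and the (2S)-enantiomer is 20, where the route is rejoined before step 12.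

2. Step 5. The lithium enolate may add to unreacted β-methoxy enone (self-condensation), proton transfer may lead to double alkylation, and O-alkylation or SN2' attack on the allylic bromide may compete. Fallback: the ketone is assembled from an amide instead of by enone alkylation. It sets out from bromide 5, which alkylates the lithium enolate of N-methoxy-N-methylacetamide (LDA, THF, −78 °C) to give (E)-6-(tert-butyldimethylsilyloxy)-N-methoxy-N,5-dimethylhex-4-enamide F5. Ethynylmagnesium bromide (THF, 0 °C) converts this Weinreb amide into (E)-8-(tert-butyldimethylsilyloxy)-7-methyloct-6-en-1-yn-3-one F6. DABCO-catalysed conjugate addition of methanol to the ynone gives the (E)-β-methoxy enone 7, where the route is rejoined before step 6.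

3. Step 9. Addition of the sulfenyl chloride may not be followed by clean loss of HCl, the chloride adduct may open ring C, or the electron-rich silyloxy arene may be sulfenylated in competition. Fallback: the C–S bond is made by cross-coupling instead of electrophilic sulfenylation. It sets out from dihydropyranone 13, which is iodinated at C5 (I2, pyridine, CH2Cl2, rt) to give (2S)-2-[3,4-bis(tert-butyldimethylsilyloxy)phenyl]-5-iodo-2,3-dihydro-4H-pyran-4-one F7. Palladium-catalysed C–S coupling of this vinyl iodide with thiophenol (Pd2(dba)3, Xantphos, i-Pr2NEt, dioxane, 80 °C) gives sulfide 15, where the route is rejoined before step 10.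

**Further compounds**

F1 | step 11 | 1-{2,4-dihydroxy-3-[(E)-4-(tert-butyldimethylsilyloxy)-3-methylbut-2-enyl]phenyl}ethanone | CC(=O)c1ccc(O)c(C/C=C(\C)CO[Si](C)(C)C(C)(C)C)c1O
F2 | step 11 | (E)-3-[3,4-bis(tert-butyldimethylsilyloxy)phenyl]-1-{2,4-dihydroxy-3-[(E)-4-(tert-butyldimethylsilyloxy)-3-methylbut-2-enyl]phenyl}prop-2-en-1-one | O=C(/C=C/c1ccc(O[Si](C)(C)C(C)(C)C)c(O[Si](C)(C)C(C)(C)C)c1)c1ccc(O)c(C/C=C(\C)CO[Si](C)(C)C(C)(C)C)c1O
F3 | step 11 | racemic 2-[3,4-bis(tert-butyldimethylsilyloxy)phenyl]-8-[(E)-4-(tert-butyldimethylsilyloxy)-3-methylbut-2-enyl]-7-hydroxychroman-4-one | C/C(=C\Cc1c(O)ccc2c1OC(c1ccc(O[Si](C)(C)C(C)(C)C)c(O[Si](C)(C)C(C)(C)C)c1)CC2=O)CO[Si](C)(C)C(C)(C)C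
F4 | step 11 | (2R)-2-[3,4-bis(tert-butyldimethylsilyloxy)phenyl]-8-[(E)-4-(tert-butyldimethylsilyloxy)-3-methylbut-2-enyl]-7-hydroxychroman-4-one | C/C(=C\Cc1c(O)ccc2c1O[C@@H](c1ccc(O[Si](C)(C)C(C)(C)C)c(O[Si](C)(C)C(C)(C)C)c1)CC2=O)CO[Si](C)(C)C(C)(C)C
F5 | step 5 | (E)-6-(tert-butyldimethylsilyloxy)-N-methoxy-N,5-dimethylhex-4-enamide | CON(C)C(=O)CC/C=C(\C)CO[Si](C)(C)C(C)(C)C
F6 | step 5 | (E)-8-(tert-butyldimethylsilyloxy)-7-methyloct-6-en-1-yn-3-one | C#CC(=O)CC/C=C(\C)CO[Si](C)(C)C(C)(C)C
F7 | step 9 | (2S)-2-[3,4-bis(tert-butyldimethylsilyloxy)phenyl]-5-iodo-2,3-dihydro-4H-pyran-4-one | O=C1C(I)=CO[C@H](c2ccc(O[Si](C)(C)C(C)(C)C)c(O[Si](C)(C)C(C)(C)C)c2)C1
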